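**Retrosynthetic overview**

1. Feature: in ring B the tertiary carbinol C8 (OH, C17) is bonded directly to the methine C9, and 8-O stands γ to C12. This is the γ-hydroxy-ester retron of a ketyl/enoate union. C5 and C10 are trans on ring A.
2. Side chain: C15 acetate ⇐ 8,15-diol; C13 ⇐ Ru–BINAP hydrogenation of the 13E allylic alcohol ⇐ methylalumination/hydroxymethylation of a C13≡C14 alkyne ⇐ acetylide + C12 iodide ⇐ ester 14.
3. Ring B: C8–C9 ⇐ SmI2 ketyl–enoate cyclisation of the ring-A keto enoate 13 (C5 3-oxobutyl, C10 acrylate).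
4. Enoate ⇐ HWE on the C10 aldehyde ⇐ ozonolysis of a propenyl group; C5–C6 and C10–C9 ⇐ Cu-catalysed asymmetric conjugate addition/enolate allylation on enone 1.
5. Ring order: ring A is present in 1; ring B is closed in step 7.

Key step: step 7

Remark: labdane numbering is used throughout; enone 1 is taken as a catalogue compound, and the catalyst antipode in step 1 is the one that attacks the Si face of C3 of 1.
Remark: the ester carbon of 14 (C12) is a methylene in the target, so C13–C16 are added at a C12 iodide; the 8-hydroxyl is silylated first because a free 8-OH would displace a C12 leaving group to give the 8,12-ether.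

**Route**

Step 1
Reactants: 1 2,4,4-trimethylcyclohex-2-en-1-one; 2 2-(2-bromoethyl)-2-methyl-1,3-dioxolane
Product: 5 (2R,3S)-2-allyl-2,4,4-trimethyl-3-[2-(2-methyl-1,3-dioxolan-2-yl)ethyl]cyclohexan-1-one, via Grignard reagent 3 (not isolated), via magnesium enolate 4 (not isolated)
Conditions: 2, Mg, THF, ≤25 °C; then 1, Cu(OTf)2 (5 mol %), chiral imidazolinium NHC precursor (6 mol %), Et2O, −30 °C, slow addition; then allyl iodide, DMPU, −30 °C → rt
Reagents that add atoms: allyl iodide, C=CCI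
Why: Copper–NHC-catalysed asymmetric conjugate addition of a Grignard reagent to a 2-methylcycloalkenone with alkylation of the magnesium enolate: the catalyst delivers the alkyl group to the Si face of C3 (3S, labdane C5), and allyl iodide then attacks the tetrasubstituted enolate anti to the new pseudoaxial side chain, so the quaternary centre (2R, labdane C10) should carry allyl trans to that chain.

Step 2
Reactants: 5 (2R,3S)-2-allyl-2,4,4-trimethyl-3-[2-(2-methyl-1,3-dioxolan-2-yl)ethyl]cyclohexan-1-one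
Product: 7 2-{2-[(1S,2R)-2-allyl-2,6,6-trimethylcyclohexyl]ethyl}-2-methyl-1,3-dioxolane, via hydrazone 6 (not isolated)
Conditions: N2H4·H2O, KOH, diethylene glycol, 130 °C then 200 °C, N2 atmosphere
Reagents that add atoms: none
Why: Wolff–Kishner reduction (Huang–Minlon) removes the ketone under basic conditions that leave the dioxolane intact; the quaternary α-carbon cannot epimerise, and any base-induced allyl-to-propenyl shift only anticipates step 3.

Step 3
Reactants: 7 2-{2-[(1S,2R)-2-allyl-2,6,6-trimethylcyclohexyl]ethyl}-2-methyl-1,3-dioxolane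
Product: 8 2-methyl-2-{2-[(1S,2R)-2,6,6-trimethyl-2-[(E)-prop-1-enyl]cyclohexyl]ethyl}-1,3-dioxolane
Conditions: RuHCl(CO)(PPh3)3 (3 mol %), toluene, 80 °C
Reagents that add atoms: none
Why: Ruthenium-hydride-catalysed alkene isomerisation (hydrometalation/β-hydride elimination) moves the terminal double bond to the more stable 1-propenyl position, where it stops because C10 is quaternary; the E/Z ratio is irrelevant for step 4.

Step 4
Reactants: 8 2-methyl-2-{2-[(1S,2R)-2,6,6-trimethyl-2-[(E)-prop-1-enyl]cyclohexyl]ethyl}-1,3-dioxolane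
Product: 10 (1S,2S)-1,3,3-trimethyl-2-[2-(2-methyl-1,3-dioxolan-2-yl)ethyl]cyclohexane-1-carbaldehyde, via ozonide 9 (not isolated)
Conditions: O3, CH2Cl2, −78 °C; then PPh3, −78 °C → rt
Reagents that add atoms: ozone, [O-][O+]=O
Why: Ozonolysis with reductive work-up cleaves the propenyl group to the C10 aldehyde, which has no α-hydrogen and cannot epimerise; the ketone ketal has no acetal C–H and is inert to ozone.

Step 5
Reactants: 10 (1S,2S)-1,3,3-trimethyl-2-[2-(2-methyl-1,3-dioxolan-2-yl)ethyl]cyclohexane-1-carbaldehyde; 11 trimethyl phosphonoacetate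
Product: 12 methyl (E)-3-{(1R,2S)-1,3,3-trimethyl-2-[2-(2-methyl-1,3-dioxolan-2-yl)ethyl]cyclohexyl}prop-2-enoate
Conditions: NaH, THF, 0 °C → 50 °C
Reagents that add atoms: none
Why: Horner–Wadsworth–Emmons olefination of the non-enolisable aldehyde with the stabilised phosphonate anion should give the E-enoate, as is usual for α-branched aldehydes.

Step 6
Reactants: 12 methyl (E)-3-{(1R,2S)-1,3,3-trimethyl-2-[2-(2-methyl-1,3-dioxolan-2-yl)ethyl]cyclohexyl}prop-2-enoate
Product: 13 methyl (E)-3-[(1R,2S)-1,3,3-trimethyl-2-(3-oxobutyl)cyclohexyl]prop-2-enoate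
Conditions: 1 M HCl, THF, rt
Reagents that add atoms: water, O
Why: Acid-catalysed ketal hydrolysis frees the methyl ketone without touching the enoate or the two stereocentres, neither of which is α to a carbonyl.

Step 7
Reactants: 13 methyl (E)-3-[(1R,2S)-1,3,3-trimethyl-2-(3-oxobutyl)cyclohexyl]prop-2-enoate
Product: 14 methyl 2-[(1R,2R,4aS,8aS)-2-hydroxy-2,5,5,8a-tetramethyldecahydronaphthalen-1-yl]acetate (methyl 8α-hydroxy-13,14,15,16-tetranorlabdan-12-oate)
Conditions: SmI2 (2.5 equiv), HMPA (6 equiv), t-BuOH (2 equiv), THF (0.01 M), −78 °C → 0 °C; cold aq. NaHCO3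
Reagents that add atoms: none
Why: SmI2–HMPA transfers one electron to the C8 methyl ketone to give a samarium(III) ketyl whose carbon radical adds to C9, the β-carbon of the E-enoate on C10, forming C8–C9 and closing ring B in a 6-exo-trig mode; a second electron turns the C11 α-ester radical into a samarium enolate, which t-BuOH protonates. The closest known reaction type is the SmI2-mediated ketyl–olefin (ketone–enoate) reductive cyclisation that gives trans γ-hydroxy esters. Ring B should close through a chair transition state fused trans to ring A across the existing C5–C10 bond. C9 is controlled by this fusion: the enoate arm sits equatorial (9β-CH2CO2Me, 9α-H), because an axial arm would be syn-diaxial to H-5 and H-7. C8 is controlled by the ketyl substituents: the HMPA-solvated O–Sm group is far bulkier than methyl and takes the equatorial 8α site, trans to the ester arm, which leaves C17 axial (β) beside C20. The step needs the trans-diequatorial O/arm mode over the cis mode and ring closure over simple reduction; the quaternary C10 (no enolisation or β-elimination at the acceptor), the E-enoate, high dilution and the slow proton donor are meant to secure this, and a cis isomer would show itself by ready lactonisation.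

Step 8
Reactants: 14 methyl 2-[(1R,2R,4aS,8aS)-2-hydroxy-2,5,5,8a-tetramethyldecahydronaphthalen-1-yl]acetate
Product: 15 methyl 2-[(1R,2R,4aS,8aS)-2,5,5,8a-tetramethyl-2-(triethylsilyloxy)decahydronaphthalen-1-yl]acetate
Conditions: TESOTf, 2,6-lutidine, CH2Cl2, −78 °C → 0 °C
Reagents that add atoms: triethylsilyl trifluoromethanesulfonate, CC[Si](CC)(CC)OS(=O)(=O)C(F)(F)F
Why: Silylation with a silyl triflate and a hindered pyridine base protects the hindered tertiary 8-hydroxyl, so that the later C12 iodide cannot close to the 8,12-ether.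

Step 9
Reactants: 15 methyl 2-[(1R,2R,4aS,8aS)-2,5,5,8a-tetramethyl-2-(triethylsilyloxy)decahydronaphthalen-1-yl]acetate
Product: 16 2-[(1R,2R,4aS,8aS)-2,5,5,8a-tetramethyl-2-(triethylsilyloxy)decahydronaphthalen-1-yl]ethan-1-ol
Conditions: LiAlH4, Et2O, 0 °C; Fieser work-up
Reagents that add atoms: none
Why: Hydride reduction of the ester with LiAlH4 gives the primary C12 alcohol and leaves the silyl ether and all stereocentres untouched.

Step 10
Reactants: 16 2-[(1R,2R,4aS,8aS)-2,5,5,8a-tetramethyl-2-(triethylsilyloxy)decahydronaphthalen-1-yl]ethan-1-ol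
Product: 17 triethyl{[(1R,2R,4aS,8aS)-1-(2-iodoethyl)-2,5,5,8a-tetramethyldecahydronaphthalen-2-yl]oxy}silane
Conditions: I2, PPh3, imidazole, CH2Cl2, 0 °C → rt
Reagents that add atoms: iodine, II
Why: Appel-type iodination (PPh3/I2/imidazole) converts the primary alcohol into the iodide by SN2 displacement of the oxyphosphonium group under buffered conditions that the tertiary silyl ether tolerates.

Step 11
Reactants: 17 triethyl{[(1R,2R,4aS,8aS)-1-(2-iodoethyl)-2,5,5,8a-tetramethyldecahydronaphthalen-2-yl]oxy}silane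
Product: 18 {[(1R,2R,4aS,8aS)-1-(but-3-yn-1-yl)-2,5,5,8a-tetramethyldecahydronaphthalen-2-yl]oxy}triethylsilane
Conditions: lithium acetylide–ethylenediamine complex, DMSO, rt
Reagents that add atoms: lithium acetylide (ethylenediamine complex), [Li]C#C
Why: SN2 alkylation of lithium acetylide by the unhindered primary iodide adds C13 and C14 as a terminal alkyne, and the silylated 8-oxygen cannot compete for the iodide.

Step 12
Reactants: 18 {[(1R,2R,4aS,8aS)-1-(but-3-yn-1-yl)-2,5,5,8a-tetramethyldecahydronaphthalen-2-yl]oxy}triethylsilane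
Product: 20 (2E)-3-methyl-5-[(1R,2R,4aS,8aS)-2,5,5,8a-tetramethyl-2-(triethylsilyloxy)decahydronaphthalen-1-yl]pent-2-en-1-ol, via alkenylalane 19 (not isolated)
Conditions: AlMe3 (3 equiv), Cp2ZrCl2 (0.3 equiv), CH2Cl2, 0 °C → rt; then n-BuLi, THF, −78 °C; (CH2O)n, → rt
Reagents that add atoms: trimethylaluminium, C[Al](C)C; formaldehyde (as paraformaldehyde), C=O
Why: Negishi zirconium-catalysed carboalumination adds methyl and aluminium syn across the alkyne with methyl on the internal carbon C13, and the alanate of 19 adds to formaldehyde with retention, which fixes the 13E trisubstituted allylic alcohol.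

Step 13
Reactants: 20 (2E)-3-methyl-5-[(1R,2R,4aS,8aS)-2,5,5,8a-tetramethyl-2-(triethylsilyloxy)decahydronaphthalen-1-yl]pent-2-en-1-ol
Product: 21 (3S)-3-methyl-5-[(1R,2R,4aS,8aS)-2,5,5,8a-tetramethyl-2-(triethylsilyloxy)decahydronaphthalen-1-yl]pentan-1-ol
Conditions: H2 (100 atm), Ru(OAc)2[(R)-BINAP] (1 mol %), MeOH–CH2Cl2 (4:1), 25 °C
Reagents that add atoms: none
Why: Noyori asymmetric hydrogenation of an allylic alcohol: the hydroxyl binds ruthenium and (R)-BINAP selects the alkene face as in geraniol → (S)-citronellol, which should set C13 as S under catalyst control.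

Step 14
Reactants: 21 (3S)-3-methyl-5-[(1R,2R,4aS,8aS)-2,5,5,8a-tetramethyl-2-(triethylsilyloxy)decahydronaphthalen-1-yl]pentan-1-ol
Product: 22 (3S)-5-[(1R,2R,4aS,8aS)-2-hydroxy-2,5,5,8a-tetramethyldecahydronaphthalen-1-yl]-3-methylpentan-1-ol ((13S)-labdane-8α,15-diol)
Conditions: TBAF, THF, 50 °C
Reagents that add atoms: none
Why: Fluoride-mediated desilylation frees the tertiary 8α-hydroxyl under non-acidic conditions, which avoids ionisation or dehydration at C8.

Step 15
Reactants: 22 (3S)-5-[(1R,2R,4aS,8aS)-2-hydroxy-2,5,5,8a-tetramethyldecahydronaphthalen-1-yl]-3-methylpentan-1-ol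
Product: 23 (3S)-5-[(1R,2R,4aS,8aS)-2-hydroxy-2,5,5,8a-tetramethyldecahydronaphthalen-1-yl]-3-methylpentyl acetate (CNP0188939.1)
Conditions: Ac2O, pyridine, CH2Cl2, 0 °C → rt
Reagents that add atoms: acetic anhydride, CC(=O)OC(C)=O
Why: Acylation with acetic anhydride in pyridine is selective for the primary C15 hydroxyl, because the hindered tertiary 8α-hydroxyl does not react under these conditions.

**Compound list**

1 | 2,4,4-trimethylcyclohex-2-en-1-one | CC1=CC(C)(C)CCC1=O | starting material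
2 | 2-(2-bromoethyl)-2-methyl-1,3-dioxolane | CC1(CCBr)OCCO1 | starting material
3 | [2-(2-methyl-1,3-dioxolan-2-yl)ethyl]magnesium bromide | CC1(CC[Mg]Br)OCCO1 | intermediate (not isolated)
4 | bromomagnesium enolate of 2,4,4-trimethyl-3-[2-(2-methyl-1,3-dioxolan-2-yl)ethyl]cyclohexanone | CC1=C(O[Mg]Br)CCC(C)(C)[C@@H]1CCC1(C)OCCO1 | intermediate (not isolated)
5 | (2R,3S)-2-allyl-2,4,4-trimethyl-3-[2-(2-methyl-1,3-dioxolan-2-yl)ethyl]cyclohexan-1-one | C=CC[C@@]1(C)C(=O)CCC(C)(C)[C@@H]1CCC1(C)OCCO1 | intermediate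
6 | hydrazone of 5 | C=CC[C@@]1(C)C(=NN)CCC(C)(C)[C@@H]1CCC1(C)OCCO1 | intermediate (not isolated)
7 | 2-{2-[(1S,2R)-2-allyl-2,6,6-trimethylcyclohexyl]ethyl}-2-methyl-1,3-dioxolane | C=CC[C@@]1(C)CCCC(C)(C)[C@@H]1CCC1(C)OCCO1 | intermediate
8 | 2-methyl-2-{2-[(1S,2R)-2,6,6-trimethyl-2-[(E)-prop-1-enyl]cyclohexyl]ethyl}-1,3-dioxolane | C/C=C/[C@@]1(C)CCCC(C)(C)[C@@H]1CCC1(C)OCCO1 | intermediate
9 | secondary ozonide of 8 (3-methyl-5-cyclohexyl-1,2,4-trioxolane, mixture at the trioxolane carbons) | CC1OOC(O1)[C@@]1(C)CCCC(C)(C)[C@@H]1CCC1(C)OCCO1 | intermediate (not isolated)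
10 | (1S,2S)-1,3,3-trimethyl-2-[2-(2-methyl-1,3-dioxolan-2-yl)ethyl]cyclohexane-1-carbaldehyde | O=C[C@@]1(C)CCCC(C)(C)[C@@H]1CCC1(C)OCCO1 | intermediate
11 | trimethyl phosphonoacetate | COC(=O)CP(=O)(OC)OC | starting material
12 | methyl (E)-3-{(1R,2S)-1,3,3-trimethyl-2-[2-(2-methyl-1,3-dioxolan-2-yl)ethyl]cyclohexyl}prop-2-enoate | COC(=O)/C=C/[C@@]1(C)CCCC(C)(C)[C@@H]1CCC1(C)OCCO1 | intermediate
13 | methyl (E)-3-[(1R,2S)-1,3,3-trimethyl-2-(3-oxobutyl)cyclohexyl]prop-2-enoate | COC(=O)/C=C/[C@@]1(C)CCCC(C)(C)[C@@H]1CCC(C)=O | intermediate (key-step precursor)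
14 | methyl 2-[(1R,2R,4aS,8aS)-2-hydroxy-2,5,5,8a-tetramethyldecahydronaphthalen-1-yl]acetate | COC(=O)C[C@@H]1[C@@]2(C)CCCC(C)(C)[C@@H]2CC[C@@]1(C)O | intermediate (key-step product)
15 | methyl 2-[(1R,2R,4aS,8aS)-2,5,5,8a-tetramethyl-2-(triethylsilyloxy)decahydronaphthalen-1-yl]acetate | COC(=O)C[C@@H]1[C@@]2(C)CCCC(C)(C)[C@@H]2CC[C@@]1(C)O[Si](CC)(CC)CC | intermediate
16 | 2-[(1R,2R,4aS,8aS)-2,5,5,8a-tetramethyl-2-(triethylsilyloxy)decahydronaphthalen-1-yl]ethan-1-ol | OCC[C@@H]1[C@@]2(C)CCCC(C)(C)[C@@H]2CC[C@@]1(C)O[Si](CC)(CC)CC | intermediate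
17 | triethyl{[(1R,2R,4aS,8aS)-1-(2-iodoethyl)-2,5,5,8a-tetramethyldecahydronaphthalen-2-yl]oxy}silane | ICC[C@@H]1[C@@]2(C)CCCC(C)(C)[C@@H]2CC[C@@]1(C)O[Si](CC)(CC)CC | intermediate
18 | {[(1R,2R,4aS,8aS)-1-(but-3-yn-1-yl)-2,5,5,8a-tetramethyldecahydronaphthalen-2-yl]oxy}triethylsilane | C#CCC[C@@H]1[C@@]2(C)CCCC(C)(C)[C@@H]2CC[C@@]1(C)O[Si](CC)(CC)CC | intermediate
19 | (E)-alkenyl(dimethyl)alane from 18 (Al on C14, cis to the new C13 methyl) | C[Al](C)/C=C(\C)CC[C@@H]1[C@@]2(C)CCCC(C)(C)[C@@H]2CC[C@@]1(C)O[Si](CC)(CC)CC | intermediate (not isolated)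
20 | (2E)-3-methyl-5-[(1R,2R,4aS,8aS)-2,5,5,8a-tetramethyl-2-(triethylsilyloxy)decahydronaphthalen-1-yl]pent-2-en-1-ol | OC/C=C(\C)CC[C@@H]1[C@@]2(C)CCCC(C)(C)[C@@H]2CC[C@@]1(C)O[Si](CC)(CC)CC | intermediate
21 | (3S)-3-methyl-5-[(1R,2R,4aS,8aS)-2,5,5,8a-tetramethyl-2-(triethylsilyloxy)decahydronaphthalen-1-yl]pentan-1-ol | OCC[C@@H](C)CC[C@@H]1[C@@]2(C)CCCC(C)(C)[C@@H]2CC[C@@]1(C)O[Si](CC)(CC)CC | intermediate
22 | (3S)-5-[(1R,2R,4aS,8aS)-2-hydroxy-2,5,5,8a-tetramethyldecahydronaphthalen-1-yl]-3-methylpentan-1-ol | OCC[C@@H](C)CC[C@@H]1[C@@]2(C)CCCC(C)(C)[C@@H]2CC[C@@]1(C)O | intermediate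
23 | (3S)-5-[(1R,2R,4aS,8aS)-2-hydroxy-2,5,5,8a-tetramethyldecahydronaphthalen-1-yl]-3-methylpentyl acetate | CC(=O)OCC[C@@H](C)CC[C@@H]1[C@@]2(C)CCCC(C)(C)[C@@H]2CC[C@@]1(C)O | target

**Step count**

Total: 15 steps. Longest linear sequence: 15 steps (1 → 23; reagent 3 is made in the flask of step 1).

**Steps most likely to fail**

1. Step 7. The desired transition state carries the C17 methyl axial beside C20, so facial selectivity at the ketyl carbon may erode and the cis mode may compete; the enoate may also be reduced without ring closure. The fallback sets out from 13 and keeps the C8–C9 bond but re-sets C8 by ionic chemistry. The cyclisation product enriched in the C8 epimer, methyl 8β-hydroxy-8-epi-13,14,15,16-tetranorlabdan-12-oate F1, is dehydrated (SOCl2, pyridine, 0 °C; anti elimination of the axial hydroxyl) to methyl 13,14,15,16-tetranorlabd-7-en-12-oate F2. Saponification (LiOH, THF–H2O) gives 13,14,15,16-tetranorlabd-7-en-12-oic acid F3. Proton-induced lactonisation under kinetic control (MeSO3H, CH2Cl2, −20 °C; protonation at C7 and capture of the C8 cation by the equatorial carboxyl, as in the acid cyclisations of homofarnesic-type acids) should give the trans-fused lactone sclareolide F4. Opening with KOH to potassium 8α-hydroxy-13,14,15,16-tetranorlabdan-12-oate F5 and methylation with MeI in DMF returns to the route at 14. The same last two operations would return any trans lactone formed in step 7 to 14.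

2. Step 1. Conjugate addition at the neopentyl β-carbon of the α-methyl enone may be slow, with competing 1,2-addition, insufficient enantiofacial discrimination or incomplete C-allylation of the hindered magnesium enolate. The fallback sets out from 1 and replaces catalytic asymmetric addition by reagent-controlled reduction and chirality transfer.
   - CBS reduction ((R)-Me-CBS, catecholborane, toluene, −78 °C) gives (S)-2,4,4-trimethylcyclohex-2-en-1-ol F6.
   - Picolinic acid, DCC and DMAP give (S)-2,4,4-trimethylcyclohex-2-en-1-yl picolinate F7.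
   - Anti-SN2′ substitution with Grignard reagent 3 and CuBr·SMe2 transfers the C–O chirality to C5 and gives 2-methyl-2-{2-[(1S)-2,6,6-trimethylcyclohex-2-en-1-yl]ethyl}-1,3-dioxolane F8.
   - Hydroboration–oxidation (BH3·THF; NaOH, H2O2) anti to the side chain gives (1S,2S,3R)-2,4,4-trimethyl-3-[2-(2-methyl-1,3-dioxolan-2-yl)ethyl]cyclohexan-1-ol F9.
   - Dess–Martin oxidation gives (3R)-2,4,4-trimethyl-3-[2-(2-methyl-1,3-dioxolan-2-yl)ethyl]cyclohexan-1-one F10 (C2 epimers).
   - TMSCl, NaI and Et3N in MeCN (thermodynamic conditions) give the tetrasubstituted trimethylsilyl enol ether F11.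
   - MeLi in THF releases the lithium enolate F12, and allylation with allyl iodide and HMPA anti to the side chain rejoins the route at 5.

3. Step 2. Hydrazone formation at the carbonyl flanked by the quaternary C10 may be slow, giving azine formation, or diimide (from adventitious air) may reduce the allyl group. The fallback sets out from 5 and replaces the ionic deoxygenation by a radical one: LiAlH4 gives (2R,3S)-2-allyl-2,4,4-trimethyl-3-[2-(2-methyl-1,3-dioxolan-2-yl)ethyl]cyclohexan-1-ol F13 (either carbinol epimer); NaH, CS2 and MeI give its S-methyl xanthate F14; Bu3SnH and AIBN in toluene at 90 °C (Barton–McCombie) return to the route at 7.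

If step 1 gives incomplete enantiomeric purity, recrystallisation of 14 or 22 would be tried to raise it, should they prove crystalline.

**Further compounds**

F1 | step 7 | methyl 8β-hydroxy-8-epi-13,14,15,16-tetranorlabdan-12-oate | COC(=O)C[C@@H]1[C@@]2(C)CCCC(C)(C)[C@@H]2CC[C@]1(C)O
F2 | step 7 | methyl 13,14,15,16-tetranorlabd-7-en-12-oate | COC(=O)C[C@@H]1[C@@]2(C)CCCC(C)(C)[C@@H]2CC=C1C
F3 | step 7 | 13,14,15,16-tetranorlabd-7-en-12-oic acid | OC(=O)C[C@@H]1[C@@]2(C)CCCC(C)(C)[C@@H]2CC=C1C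
F4 | step 7 | sclareolide (8α,12-olide) | O=C1C[C@@H]2[C@@]3(C)CCCC(C)(C)[C@@H]3CC[C@@]2(C)O1
F5 | step 7 | potassium 8α-hydroxy-13,14,15,16-tetranorlabdan-12-oate | [K+].[O-]C(=O)C[C@@H]1[C@@]2(C)CCCC(C)(C)[C@@H]2CC[C@@]1(C)O
F6 | step 1 | (S)-2,4,4-trimethylcyclohex-2-en-1-ol | CC1=CC(C)(C)CC[C@@H]1O
F7 | step 1 | (S)-2,4,4-trimethylcyclohex-2-en-1-yl picolinate | CC1=CC(C)(C)CC[C@@H]1OC(=O)c1ccccn1
F8 | step 1 | 2-methyl-2-{2-[(1S)-2,6,6-trimethylcyclohex-2-en-1-yl]ethyl}-1,3-dioxolane | CC1=CCCC(C)(C)[C@@H]1CCC1(C)OCCO1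
F9 | step 1 | (1S,2S,3R)-2,4,4-trimethyl-3-[2-(2-methyl-1,3-dioxolan-2-yl)ethyl]cyclohexan-1-ol | C[C@@H]1[C@@H](O)CCC(C)(C)[C@@H]1CCC1(C)OCCO1
F10 | step 1 | (3R)-2,4,4-trimethyl-3-[2-(2-methyl-1,3-dioxolan-2-yl)ethyl]cyclohexan-1-one (C2 epimers) | CC1C(=O)CCC(C)(C)[C@@H]1CCC1(C)OCCO1
F11 | step 1 | trimethylsilyl enol ether of F10 (tetrasubstituted) | CC1=C(O[Si](C)(C)C)CCC(C)(C)[C@@H]1CCC1(C)OCCO1
F12 | step 1 | lithium enolate from F11 | CC1=C(O[Li])CCC(C)(C)[C@@H]1CCC1(C)OCCO1
F13 | step 2 | (2R,3S)-2-allyl-2,4,4-trimethyl-3-[2-(2-methyl-1,3-dioxolan-2-yl)ethyl]cyclohexan-1-ol | C=CC[C@@]1(C)C(O)CCC(C)(C)[C@@H]1CCC1(C)OCCO1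
F14 | step 2 | O-cyclohexyl S-methyl xanthate of F13 | C=CC[C@@]1(C)C(OC(=S)SC)CCC(C)(C)[C@@H]1CCC1(C)OCCO1
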